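While X and Q, charged equal, turn into product and nothing else, a percentage point of excess in the product converts into excess in the remaining substrate at an exchange rate, and I reckoned that rate first for this flask, a kinetic resolution of X and Q by single-handed J.

| setting | Saturday's | Tuesday's | Monday's | flask |
|---|---|---|---|---|
| X | 0.10 M | 0.10 M | 0.20 M | 0.10 M |
| Q | 0.10 M | 0.10 M | 0.20 M | 0.10 M |
| E | 1 equiv | 4 equiv | 2 equiv | 2.00 equiv |
| G | 0.1 mol% | 0.1 mol% | 0.1 mol% | 0.1 mol% |
| remark | run made earlier | run made earlier | run made earlier |  |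
| time |  |  |  | 25 h |

| run | time / h | X / % | Q / % | L / % |
|---|---|---|---|---|
| Saturday's | 4.00 | 50.0 | 50.4 | 0 |
| Saturday's | 8.00 | 49.2 | 49.6 | 0.5 |
| Saturday's | 10.0 | 49.3 | 49.4 | 0.2 |
| Saturday's | 15.0 | 48.1 | 49.8 | 1.1 |
| Saturday's | 20.0 | 47.1 | 47.8 | 3.5 |
| Saturday's | 25.0 | 45.7 | 47.3 | 3.7 |
| Tuesday's | 2.00 | 49.8 | 50.6 | 0.1 |
| Tuesday's | 3.00 | 50.7 | 49.5 | 0 |
| Tuesday's | 5.00 | 49.8 | 50.0 | 0.8 |
| Tuesday's | 8.00 | 50.2 | 49.5 | 0.8 |
| Tuesday's | 10.0 | 48.9 | 48.9 | 0.9 |
| Tuesday's | 15.0 | 46.8 | 48.5 | 2.1 |
| Tuesday's | 25.0 | 45.9 | 46.0 | 4.3 |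
| Monday's | 2.00 | 50.0 | 49.6 | 0.5 |
| Monday's | 6.00 | 50.5 | 50.4 | 0 |
| Monday's | 12.0 | 49.3 | 48.9 | 0.6 |
| Monday's | 20.0 | 47.0 | 48.3 | 3.0 |
| Monday's | 25.0 | 47.9 | 46.6 | 2.7 |

(each reading ± 0.5 percentage points)

- part of the X and Q charged together that has reacted at 25 h
- excess of L over Z in the product at 25 h
- excess of Q over X among what is left of the two at 25 h

- J is single-handed; X and Q are mirror images of each other, charged as a racemate, each of them at the stated concentration
- solid, in amounts per volume of the solution: E
- at the start none of E is in solution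
- an excess is the difference of the two amounts in percent of their sum
- an excess is below zero if the other one leads
- the handed part of J does not stay in what it makes, so the products of the two hands are mirror images too

Saturday's and Tuesday's runs differed from the flask in E alone, and their readings of X and Q at 25 h gave a mean conversion c of 7.55%. X and Q were charged equal, so as long as both went into product and nowhere else, Q left minus X left equalled L minus Z. On that condition the excess of Q left was the product excess e = (L − Z)/(L + Z) times the lever λ, conversion over the unreacted part: 0.0817.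

Z was unread, so I took it as the shortfall of the three read species. The same two runs at 25 h gave e = 5.96%, which I chose as a floor, and Saturday's readings at 20.0 h gave 37.3%, which I chose as a ceiling. Through λ, my bracket on the excess of Q ran from 0.487% to 3.04%, an estimate with the scatter of its readings, not a proven bound.

The forecast gave c 7.5%, e 10% and an excess of Q of 0.8%, saying “That makes L slightly favoured”; that last value lay inside my bracket.

The flask gave c 7.17%, e 31.3%, 21 percentage points above the forecast, and an excess of Q of 1.44%, inside the bracket.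

    J + Q → Z (k = 0.180 M⁻¹ h⁻¹)
    J + X → L (k = 0.350 M⁻¹ h⁻¹)
    X + D ⇌ Q + D, rate k3*[D]*[X] forward; the back reaction follows from the equilibrium constant (k = 330 M⁻¹ h⁻¹)
    E ⇌ J, rate k4*(cs4 - [J]) while solid is left; crystals form when [J] > cs4 (solubility = 0.0870 M, k = 0.0170 h⁻¹)
    G → D (k = 0.150 h⁻¹)

The scheme interconverts X and Q over D, the form that G becomes, and in the flask D stood at 97.6% of the catalyst charged at 25.0 h. The lever from the earlier runs, put on the flask's e, asks 2.56%, more than the 1.44% found. With 0.06 mol% of G, the lever on that neighbour's e of 31.2% asks 2.55%, and that neighbour holds 1.74%.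

All runs stem from a simulated flask with constants of no real substance; scatter was added.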